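**Retrosynthetic overview**
- The target is the O11 (E)-caffeate of (−)-drimenol. The side chain is removed first: the cinnamate C=C by a Knoevenagel–Doebner disconnection (3,4-dihydroxybenzaldehyde + malonic half-ester), and the acyl–O11 bond by alcoholysis of Meldrum's acid.
- Feature on which the plan rests (drimane numbering: ring A = C1–C5 + C10, gem-dimethyl at C4; ring B = C5–C10, C7=C8, C12 on C8, C11H2O on C9, C15 on C10): all fifteen carbons, O11 and the head-to-tail methyl pattern are those of (2E,6E)-farnesol, so only C4–C5 and C9–C10 are missing.
- Key disconnection: both bonds form in one proton-initiated cation–olefin cascade inside a squalene–hopene cyclase. Ring A closes first, ring B second, and loss of H7 leaves C7=C8. C5, C10 and C9 are all set in this event.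
- No protecting group is used, and the three stereocentres are not touched afterwards.

Key step: step 1

Assumption: 1 is bought isomerically pure (a 2Z contaminant would deliver the C9 epimer), and the cyclase is a variant of the Alicyclobacillus acidocaldarius enzyme picked from a focused active-site library by screening for loss of H7, the parent enzyme being already competent for the same bicyclization.

Step 1
Reactants: 1 (2E,6E)-farnesol
Product: 2 (−)-drimenol [(5S,9S,10S)-drim-7-en-11-ol; trans-decalin, H5 α, C15 β, C11 β-equatorial]
Conditions: AacSHC variant (squalene–hopene cyclase of Alicyclobacillus acidocaldarius, heat-clarified E. coli lysate), 1 (5–10 mM), sodium citrate buffer pH 6.0, 0.2% Triton X-100, 50 °C, 48–72 h; MTBE extraction; AgNO3–SiO2 chromatography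
Reagents that add atoms: none
Why: Known reaction type, the Brønsted-acid cation–olefin polycyclization run by class 2 terpene cyclases on farnesyl substrates: the aspartic acid of the DXDD motif protonates C3 of the terminal C3=C4 alkene of 1, which lies in a chair–chair fold, and the charge passes through the tertiary positions C4, C10 and C8 before an axial H7 is lost. Ring A closes first by 6-endo-trig attack of C5 (alkene C5=C10) on C4 and ring B second by 6-endo-trig attack of C9 (alkene C8=C9) on C10, both in the Markovnikov sense that the methyl branches of 1 dictate. Anti addition across the E alkene C5=C10 places H5 and C15 trans (5S,10S) and anti addition across the E alkene C8=C9 places C11 equatorial (9S), so the relative configuration follows from the two E alkenes in the chair–chair fold, while the absolute sense comes from the chiral cavity, which coils the chain in the same way as rings A and B of hopene. Initiation at the far end is helped by the substrate, because O11 makes C8=C9 the least basic of the three alkenes, and O11 cannot trap the C8 cation, since that would need an oxetane. The selectivity that 1 does not secure is termination: the C15 chain fills only half of a cavity shaped for a C30 chain, so water capture at C8, proton loss from C12 or C9 and early quench after ring A compete, and the variant (bulkier residues around the zone where ring B ends) is chosen to shut out water and leave a base next to H7. Isomers that remain differ in alkene type or polarity and should be removable on AgNO3-impregnated silica.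

Step 2
Reactants: 2 (−)-drimenol; 3 Meldrum's acid (2,2-dimethyl-1,3-dioxane-4,6-dione)
Product: 4 (−)-drimenyl hydrogen malonate (malonic acid mono-ester at O11)
Conditions: 3 (1.1 equiv), PhMe, 110 °C, 4–6 h
Reagents that add atoms: Meldrum's acid (3), CC1(C)OC(=O)CC(=O)O1
Why: Thermal alcoholysis of Meldrum's acid (acylal ring opening): the primary C11 hydroxyl adds to one of the two activated carbonyl groups, the ring opens and acetone is expelled, which gives the half-ester in a neutral to weakly acidic medium that touches neither C7=C8 nor C5, C9 and C10.

Step 3
Reactants: 4 (−)-drimenyl hydrogen malonate; 5 3,4-dihydroxybenzaldehyde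
Product: 7 (−)-drimenyl (E)-caffeate (target), via arylidenemalonate half-ester 6 (not isolated)
Conditions: 5 (1.1 equiv), pyridine, piperidine (0.2 equiv), Ar, 25→45 °C, 24–48 h; pyridine removed by co-evaporation with PhMe, cold aqueous citric acid wash
Reagents that add atoms: 3,4-dihydroxybenzaldehyde (5), O=Cc1ccc(O)c(O)c1
Why: Knoevenagel–Doebner condensation: piperidine activates 5 as its iminium ion, the enolised half-ester adds, loss of water gives 6, and decarboxylation in pyridine delivers the conjugated ester as the thermodynamically preferred E alkene, free phenols being tolerated and no drimane stereocentre being affected.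

**Compound list**
1 | (2E,6E)-farnesol | CC(C)=CCC/C(C)=C/CC/C(C)=C/CO | starting material
2 | (−)-drimenol, [(1S,4aS,8aS)-2,5,5,8a-tetramethyl-1,4,4a,5,6,7,8,8a-octahydronaphthalen-1-yl]methanol | CC1=CC[C@H]2C(C)(C)CCC[C@]2(C)[C@H]1CO | intermediate
3 | Meldrum's acid | CC1(C)OC(=O)CC(=O)O1 | starting material
4 | (−)-drimenyl hydrogen malonate | CC1=CC[C@H]2C(C)(C)CCC[C@]2(C)[C@H]1COC(=O)CC(=O)O | intermediate
5 | 3,4-dihydroxybenzaldehyde | O=Cc1ccc(O)c(O)c1 | starting material
6 | 2-(3,4-dihydroxybenzylidene)malonic acid mono-drimenyl ester (alkene geometry undefined, erased on decarboxylation; not isolated) | CC1=CC[C@H]2C(C)(C)CCC[C@]2(C)[C@H]1COC(=O)C(=Cc1ccc(O)c(O)c1)C(=O)O | intermediate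
7 | [(1S,4aS,8aS)-2,5,5,8a-tetramethyl-1,4,4a,5,6,7,8,8a-octahydronaphthalen-1-yl]methyl (2E)-3-(3,4-dihydroxyphenyl)prop-2-enoate | CC1=CC[C@H]2C(C)(C)CCC[C@]2(C)[C@H]1COC(=O)/C=C/c1ccc(O)c(O)c1 | target

Total step count: 3
Longest linear sequence: 3 (1 → 2 → 4 → 7)

**Steps most likely to fail**

**Step 1.**
- What may go wrong: slow turnover of a short, poorly soluble substrate that sits loosely in the large cavity, early quench after ring A, and unselective termination at C8 (water capture, proton loss from C12 or C9).
- Fallback, from 1, returning at 2: the chain receives the diphosphate anchor for which dedicated C15 cyclases are built.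
- Chlorination of 1 with N-chlorosuccinimide/Me2S (CH2Cl2, −30 to 0 °C) should give (2E,6E)-farnesyl chloride F1 without allylic transposition.
- Displacement with tris(tetrabutylammonium) hydrogen diphosphate in MeCN, followed by ion exchange to the ammonium form, gives (2E,6E)-farnesyl diphosphate F2.
- A bacterial class 2 drimenyl diphosphate synthase (HEPES–NaOH pH 7.5, MgCl2, 30 °C) takes F2 through the same C4–C5/C9–C10 cascade to drimenyl diphosphate F3. Loss of H7 is the native termination of this enzyme.
- Alkaline phosphatase added to the same pot hydrolyses F3 to 2.

**Step 3.**
- What may go wrong: slow condensation because the phenoxide form of 5 deactivates the aldehyde, decarboxylation of 4 before the C–C bond forms, and air oxidation of the catechol in the basic medium.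
- Fallback, from 2, returning at 7: the C=C bond is not made on the drimane ester at all.
- Compound 2 is esterified with commercial (E)-3,4-diacetoxycinnamic acid (EDC·HCl, DMAP, CH2Cl2, 0 °C to rt, Steglich-type coupling) to give drimenyl (E)-3,4-diacetoxycinnamate F4.
- The two aryl acetates are then removed by mild methanolysis (catalytic K2CO3, MeOH/CH2Cl2, 0 °C, argon). This should be much faster than attack on the hindered conjugated alkyl ester, and it gives 7.

**Step 2.**
- What may go wrong: slow attack of the C11 hydroxyl, which is flanked by quaternary C10, so that thermal breakdown of 3 and decarboxylation of the half-ester gain ground.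
- Fallback, from 2, returning at 4: acylation at low temperature with methyl malonyl chloride (pyridine, CH2Cl2, 0 °C) gives methyl drimenyl malonate F5.
- One equivalent of LiOH (THF/H2O, 0 °C) should cleave the unhindered methyl ester in preference to the neopentyl-like drimenyl ester. The carboxylate that forms slows further hydrolysis.
- Brief acidification with cold dilute HCl gives 4.

**Further compounds**
F1 | step 1 | (2E,6E)-farnesyl chloride | CC(C)=CCC/C(C)=C/CC/C(C)=C/CCl
F2 | step 1 | (2E,6E)-farnesyl diphosphate (drawn as free acid, handled as ammonium salt) | CC(C)=CCC/C(C)=C/CC/C(C)=C/COP(=O)(O)OP(=O)(O)O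
F3 | step 1 | (5S,9S,10S)-drim-7-en-11-yl diphosphate (drawn as free acid) | CC1=CC[C@H]2C(C)(C)CCC[C@]2(C)[C@H]1COP(=O)(O)OP(=O)(O)O
F4 | step 3 | drimenyl (E)-3,4-diacetoxycinnamate | CC1=CC[C@H]2C(C)(C)CCC[C@]2(C)[C@H]1COC(=O)/C=C/c1ccc(OC(C)=O)c(OC(C)=O)c1
F5 | step 2 | methyl drimenyl malonate | CC1=CC[C@H]2C(C)(C)CCC[C@]2(C)[C@H]1COC(=O)CC(=O)OC
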